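A closed, stirred vessel of constant volume holds free monomer, transfer agent, protic impurity and initiator. In the proposed steps, initiator starts a living end, the living end adds free monomer, and transfer agent turns it into a dead chain.

in all of them: free monomer 0.050 M
- alpha: transfer agent 5 mM; protic impurity 1 mM; initiator 0.26 mM; the very flask that is asked about, followed so far
- theta: transfer agent 5 mM; protic impurity 1 mM; initiator 0.17 mM; run made earlier
- flask: transfer agent 5.00 mM; protic impurity 1.00 mM; initiator 0.26 mM; time 2.0 min

- alpha (time / s: monomer in chains / %, free monomer / %): 10.0: 11.9, 85.3; 15.0: 24.2, 74.9; 20.0: 35.9, 62.7; 25.0: 46.2, 51.9
- theta (time / s: monomer in chains / %, free monomer / %): 10.0: 8.1, 89.8; 12.0: 11.1, 87.0; 25.0: 33.0, 64.2; 40.0: 56.4, 41.5; 80.0: 84.1, 14.2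

(each reading ± 0.5 percentage points)

- the average divides the monomer in chains by the number of chains begun, living and dead together
- steps that have been proposed: free monomer + initiator -> living end + monomer in chains; free monomer + living end -> monomer in chains + living end; living end + transfer agent -> dead chain; protic impurity + free monomer -> quenched substrate; 2 initiator -> spent initiator
- the earlier runs do not show the number of chains; that part of a forecast is a guess

* average number of monomer units in a chain (chains begun, living or dead) at 2.0 min
* part of the free monomer that has reacted at 2.0 min

Keep the ledger of free monomer, the limiting reagent of chain growth. First entry: each protic impurity takes one free monomer, so 1.00 mM against 0.050 M books 2.00% as quenched substrate, and the alpha readings at 25.0 s leave a gap of 1.90%. Second entry: the last two alpha readings give a decay of 0.0378 s⁻¹. Hold it from 25.0 s to 2.0 min, and 1.43% stays free, so the reckoned conversion is 98.6%. Third entry: the rest, 48.3 mM, stands in chains, and the books close.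

Now turn the ledger into chain length. First round: divide free monomer charged by initiator charged, which gives 192. Second round: put the ledger back in and divide the reckoned monomer in chains by initiator charged, which gives 186, the reckoned floor of the average. Each chain begun, living or dead, takes one initiator, and transfer begins none, so initiator that begins no chain lifts the average above the floor. Commit to an average above it; the earlier runs do not show how far.

The forecast says 210 and 98.5%, holding that “Transfer creates no new chains”. The flask gives 263 and 98.0%.

    free monomer + initiator → living end + monomer in chains (k = 0.810 M⁻¹ s⁻¹)
    free monomer + living end → monomer in chains + living end, rate k2*[living end]*[free monomer] (k = 320 M⁻¹ s⁻¹)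
    living end + transfer agent → dead chain (kL = 1.80 M⁻¹ s⁻¹)
    protic impurity + free monomer → quenched substrate (k = 78.0 M⁻¹ s⁻¹)
    2 initiator → spent initiator (k = 7.50 M⁻¹ s⁻¹)

Set the floor against the result: in the flask, 186 over 263 puts about 70.7% of the charged initiator into chains, 7.16% went to spent initiator, and 23% remained at 2.00 min. Do the same on the neighbour flask with 0.650 mM of initiator. Its chains hold 97.9% of the free monomer charged, so its floor is 75.3, and it gives 154. About 48.9% of its initiator began chains, 22.0% went to spent initiator, and 29% remained at 2.00 min.

(Readings and results were generated by integration for an exercise; the scatter is artificial.)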